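**Retrosynthetic overview** (carotenoid numbering; unprimed = acetylenic half with ring A, primed = 7′,8′-dihydro half with ring B)

1. C40 = C15 + C10 + C15′: two (E)-selective Wittig reactions of allylic tributylphosphonium ylides with 2,7-dimethylocta-2,4,6-trienedial form C11=C12 and C11′=C12′.
2. Ring A is taken intact from (4R,6R)-actinol (gives 3R); a Sonogashira coupling of its enol triflate with (E)-3-methylpent-2-en-4-yn-1-ol makes C6–C7≡C8 and carries 9E in unchanged.
3. Ring B is first a cyclobutane: a ketene [2+2] joins isobutylene (C1′, C2′, both methyl groups on C1′) to an alkyl(isopropenyl)ketene made from geraniol and CO2 (C3′ from CO2; C6′, C5′, C4′ and the C5′ methyl from the prenyl end; C7′–C11′ with 9′E from the rest of geraniol).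
4. Enabling feature: ring B is a cyclohex-3-en-1-ol, the carbinol C3′ being homoallylic to the tetrasubstituted C5′=C6′ bond through C4′H2. This is the retron of an alkoxide-accelerated [1,3] shift in which C3′ of a 2-isopropenylcyclobutan-1-olate (ring C3′–C2′–C1′–C6′) migrates from C6′ to C4′, so the four-membered ring grows to the six-membered ring under strain release.
5. Order of rings: ring A (bought) → cyclobutane (step 10) → ring B by expansion (step 12) → lipase resolution fixes 3′R (step 13) → fragment union and deprotection.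

Key step: step 12

Assumption: (4R,6R)-actinol 1, the (E)-enynol 5 and the all-E C10-dialdehyde 9 are taken as purchasable carotenoid building blocks.

**Ring A half**

Step 1
Reactants: 1 (4R,6R)-4-hydroxy-2,2,6-trimethylcyclohexan-1-one
Product: 2 (4R,6R)-4-(tert-butyldimethylsilyloxy)-2,2,6-trimethylcyclohexan-1-one
Conditions: TBSCl, imidazole, DMF, rt
Reagents that add atoms: tert-butyldimethylsilyl chloride, CC(C)(C)[Si](C)(C)Cl
Why: Silyl ether formation at the secondary alcohol; no stereocentre is touched and the ketone stays free for enolisation.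

Step 2
Reactants: 2 silyl ether of actinol
Product: 4 (4R)-4-(tert-butyldimethylsilyloxy)-2,6,6-trimethylcyclohex-1-en-1-yl trifluoromethanesulfonate, via lithium enolate 3 (not isolated)
Conditions: LDA, THF, −78 °C; then PhNTf2, −78 °C → rt
Reagents that add atoms: N-phenylbis(trifluoromethanesulfonimide), O=S(=O)(N(c1ccccc1)S(=O)(=O)C(F)(F)F)C(F)(F)F
Why: Enolate O-triflation; enolisation can occur only towards C6 because C2 is quaternary, so a single enol triflate should form, the C6 stereocentre is erased on purpose and C4 (later C3, R) is untouched.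

Step 3
Reactants: 4 enol triflate; 5 (2E)-3-methylpent-2-en-4-yn-1-ol
Product: 6 (2E)-5-[(4R)-4-(tert-butyldimethylsilyloxy)-2,6,6-trimethylcyclohex-1-en-1-yl]-3-methylpent-2-en-4-yn-1-ol
Conditions: Pd(PPh3)4 (cat.), CuI (cat.), i-Pr2NH, DMF, rt → 50 °C
Reagents that add atoms: none
Why: Sonogashira coupling of an alkenyl triflate with a terminal alkyne forms C6–C7; the bond is made at the sp carbon, so the (E)-geometry of the enynol (later 9E) is carried over unchanged and the free allylic alcohol is tolerated.

Step 4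
Reactants: 6 enynol
Product: 7 tert-butyl{[(1R)-4-[(3E)-5-bromo-3-methylpent-3-en-1-yn-1-yl]-3,5,5-trimethylcyclohex-3-en-1-yl]oxy}dimethylsilane
Conditions: CBr4, PPh3, CH2Cl2, −20 °C
Reagents that add atoms: carbon tetrabromide, BrC(Br)(Br)Br
Why: Appel reaction; SN2 displacement at the primary allylic carbon under neutral conditions should spare the silyl ether and the (E)-enyne.

Step 5
Reactants: 7 allylic bromide
Product: 8 tributyl{(2E)-5-[(4R)-4-(tert-butyldimethylsilyloxy)-2,6,6-trimethylcyclohex-1-en-1-yl]-3-methylpent-2-en-4-yn-1-yl}phosphonium bromide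
Conditions: PBu3, MeCN, rt
Reagents that add atoms: tributylphosphine, CCCCP(CCCC)CCCC
Why: SN2 quaternisation of the phosphine at the primary allylic bromide, without allylic transposition.

Step 6
Reactants: 8 phosphonium bromide; 9 (2E,4E,6E)-2,7-dimethylocta-2,4,6-trienedial
Product: 11 (2E,4E,6E,8E,10E)-13-[(4R)-4-(tert-butyldimethylsilyloxy)-2,6,6-trimethylcyclohex-1-en-1-yl]-2,7,11-trimethyltrideca-2,4,6,8,10-pentaen-12-ynal, via phosphorus ylide 10 (not isolated)
Conditions: NaHMDS, THF, −78 °C; then added to 9 (3 equiv), −78 → 0 °C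
Reagents that add atoms: none
Why: Wittig olefination with an allylic trialkylphosphonium ylide, a class that is (E)-selective, forms C11=C12; inverse addition to an excess of the symmetrical dialdehyde should hold the reaction at the mono-adduct.

**Ring B half**

Step 7
Reactants: 12 geraniol
Product: 13 tert-butyl{[(2E)-3,7-dimethylocta-2,6-dien-1-yl]oxy}dimethylsilane
Conditions: TBSCl, imidazole, CH2Cl2, rt
Reagents that add atoms: tert-butyldimethylsilyl chloride, CC(C)(C)[Si](C)(C)Cl
Why: Silyl ether formation at the primary allylic alcohol; the (E)-2,3-double bond (later 9′E) is untouched.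

Step 8
Reactants: 13 geranyl silyl ether
Product: 14 tert-butyl{[(2E)-6-chloro-3,7-dimethylocta-2,7-dien-1-yl]oxy}dimethylsilane (racemic)
Conditions: Ca(OCl)2, solid CO2, CH2Cl2/H2O, 0 °C
Reagents that add atoms: calcium hypochlorite, [Ca+2].[O-]Cl.[O-]Cl
Why: Ene-type allylic chlorination by hypochlorous acid; chlorine adds to the less substituted carbon of the electron-rich 6,7-double bond and a methyl proton is lost, the 2,3-double bond is deactivated by the allylic oxygen, and the new stereocentre is racemic and later becomes sp2.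

Step 9
Reactants: 14 allylic chloride
Product: 16 (5E)-7-(tert-butyldimethylsilyloxy)-5-methyl-2-(prop-1-en-2-yl)hept-5-enoic acid (racemic), via allylmagnesium chloride 15 (not isolated)
Conditions: Mg, THF, −10 °C; then CO2, −78 → 0 °C; then cold dilute HCl to pH 4
Reagents that add atoms: carbon dioxide, O=C=O
Why: Grignard carboxylation; allylmagnesium halides react with CO2 by SE2′ attack through the γ-carbon, so the carboxyl group should end on the secondary carbon and give the branched β,γ-unsaturated acid, whose racemic stereocentre is lost at the ketene stage.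

Step 10
Reactants: 16 β,γ-unsaturated acid; 17 2-methylpropene (isobutylene)
Product: 20 2-[(3E)-5-(tert-butyldimethylsilyloxy)-3-methylpent-3-en-1-yl]-3,3-dimethyl-2-(prop-1-en-2-yl)cyclobutan-1-one (racemic), via acid chloride 18 (not isolated), via alkenylketene 19 (not isolated)
Conditions: 1-chloro-N,N,2-trimethylprop-1-en-1-amine, CH2Cl2, 0 °C; then Et3N, isobutylene (large excess), toluene, sealed tube, 80 °C
Reagents that add atoms: none
Why: Thermal ketene–alkene [2+2] cycloaddition after neutral acid chloride formation and dehydrochlorination at the doubly activated α-hydrogen; the ketene carbonyl carbon should bond to the CH2 terminus of isobutylene and the ketene α-carbon to the tertiary carbon (the usual regiochemistry with 1,1-disubstituted alkenes), the vinylketene reacting only through its C=C=O unit, and the racemic quaternary stereocentre is erased in step 12.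

Step 11
Reactants: 20 cyclobutanone
Product: 21 2-[(3E)-5-(tert-butyldimethylsilyloxy)-3-methylpent-3-en-1-yl]-3,3-dimethyl-2-(prop-1-en-2-yl)cyclobutan-1-ol (racemic; both diastereomers)
Conditions: NaBH4, MeOH, 0 °C
Reagents that add atoms: none
Why: Borohydride reduction of the strained ketone; both carbinol diastereomers are acceptable because they converge in step 12.

Step 12
Reactants: 21 2-isopropenylcyclobutan-1-ol
Product: 23 4-[(3E)-5-(tert-butyldimethylsilyloxy)-3-methylpent-3-en-1-yl]-3,5,5-trimethylcyclohex-3-en-1-ol (racemic), via potassium cyclobutanolate 22 (not isolated)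
Conditions: KH, 18-crown-6, THF, 0 °C → rt; then H2O
Reagents that add atoms: none
Why: Deprotonation gives the potassium cyclobutanolate 22, whose strained C3′–C6′ bond (carbinol carbon to the quaternary allylic carbon) should cleave to an aldehyde and an allyl anion delocalised over C6′–C5′–C4′, which recloses through its unhindered primary terminus C4′ onto the aldehyde carbon C3′, a net alkoxide-accelerated [1,3] sigmatropic shift. The closest known reaction type is the alkoxide-accelerated vinylcyclobutane-to-cyclohexene rearrangement of 2-vinylcyclobutan-1-ols. Ring B closes by a 6-exo-trig carbonyl addition in which the allyl unit becomes endocyclic, which fixes the double bond as the tetrasubstituted C5′=C6′ and leaves C3′ homoallylic. C3′ is formed without control because the open intermediate is achiral, so both diastereomers of 21 should converge on racemic 23 and the configuration is set by resolution in step 13. The step needs regioselective cleavage (only C3′–C6′, not C3′–C2′, gives a stabilised carbanion) and regioselective reclosure (attack through C6′ only regenerates the four-membered ring, so strain release funnels the system to the cyclohexenolate); the silyl ether and the remote trisubstituted alkene offer no acidic or electrophilic site.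

Step 13
Reactants: 23 racemic cyclohexenol
Product: 24 (1R)-4-[(3E)-5-(tert-butyldimethylsilyloxy)-3-methylpent-3-en-1-yl]-3,5,5-trimethylcyclohex-3-en-1-yl acetate
Conditions: lipase PS (Burkholderia cepacia, immobilised), vinyl acetate, MTBE, 30 °C, stopped below half conversion
Reagents that add atoms: vinyl acetate, CC(=O)OC=C
Why: Lipase-catalysed kinetic resolution by irreversible transesterification; by the empirical rule for secondary alcohols, with the CMe2-flanked C2′ side as the large and the C4′ side as the medium substituent, the (R)-enantiomer should be acylated faster, which sets 3′R, and the unreacted half of 23 is removed by chromatography.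

Step 14
Reactants: 24 (R)-acetate
Product: 25 (1R)-4-[(3E)-5-hydroxy-3-methylpent-3-en-1-yl]-3,5,5-trimethylcyclohex-3-en-1-yl acetate
Conditions: HF·pyridine, pyridine, THF, 0 °C
Reagents that add atoms: none
Why: Fluoride-mediated desilylation of the primary allylic silyl ether under buffered conditions that should leave the acetate and both alkenes intact.

Step 15
Reactants: 25 allylic alcohol
Product: 26 (1R)-4-[(3E)-5-bromo-3-methylpent-3-en-1-yl]-3,5,5-trimethylcyclohex-3-en-1-yl acetate
Conditions: CBr4, PPh3, CH2Cl2, −20 °C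
Reagents that add atoms: carbon tetrabromide, BrC(Br)(Br)Br
Why: Appel reaction; SN2 at the primary allylic carbon keeps the (E)-geometry (later 9′E), and the acetate shields the ring hydroxyl.

Step 16
Reactants: 26 allylic bromide
Product: 27 {(2E)-5-[(4R)-4-acetoxy-2,6,6-trimethylcyclohex-1-en-1-yl]-3-methylpent-2-en-1-yl}tributylphosphonium bromide
Conditions: PBu3, MeCN, rt
Reagents that add atoms: tributylphosphine, CCCCP(CCCC)CCCC
Why: SN2 quaternisation of the phosphine at the primary allylic bromide.

**Union and deprotection**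

Step 17
Reactants: 27 ring-B phosphonium bromide; 11 C25 aldehyde
Product: 29 (3R,3′R)-3′-O-acetyl-3-O-(tert-butyldimethylsilyl)-7,8-didehydro-7′,8′-dihydro-β,β-carotene-3,3′-diol (all-E), via phosphorus ylide 28 (not isolated)
Conditions: NaHMDS (1 equiv), THF, −78 °C; then 11, −78 → 0 °C, dim light
Reagents that add atoms: none
Why: Wittig olefination with the (E)-selective allylic trialkylphosphonium ylide forms C11′=C12′; the ylide is pre-formed with a hindered amide base at low temperature so the acetate should survive, and the existing double bonds, including 9E next to the triple bond, are not equilibrated.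

Step 18
Reactants: 29 protected carotenoid
Product: 31 (3R,3′R)-7,8-didehydro-7′,8′-dihydro-β,β-carotene-3,3′-diol (all-E), via 3′-alcohol 30 (not isolated)
Conditions: K2CO3, MeOH/THF, rt; then TBAF, THF, rt, dim light
Reagents that add atoms: none
Why: Methanolysis of the acetate (transesterification) and then fluoride cleavage of the silyl ether, both non-acidic conditions that the polyene should tolerate; no stereocentre or double bond is touched.

**Compound list**

1 | (4R,6R)-4-hydroxy-2,2,6-trimethylcyclohexan-1-one | C[C@@H]1C[C@@H](O)CC(C)(C)C1=O | starting material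
2 | (4R,6R)-4-(tert-butyldimethylsilyloxy)-2,2,6-trimethylcyclohexan-1-one | C[C@@H]1C[C@@H](O[Si](C)(C)C(C)(C)C)CC(C)(C)C1=O | intermediate
3 | lithium (4R)-4-(tert-butyldimethylsilyloxy)-2,6,6-trimethylcyclohex-1-en-1-olate | [Li+].CC1=C([O-])C(C)(C)C[C@H](O[Si](C)(C)C(C)(C)C)C1 | intermediate
4 | (4R)-4-(tert-butyldimethylsilyloxy)-2,6,6-trimethylcyclohex-1-en-1-yl trifluoromethanesulfonate | CC1=C(OS(=O)(=O)C(F)(F)F)C(C)(C)C[C@H](O[Si](C)(C)C(C)(C)C)C1 | intermediate
5 | (2E)-3-methylpent-2-en-4-yn-1-ol | C#C/C(C)=C/CO | starting material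
6 | (2E)-5-[(4R)-4-(tert-butyldimethylsilyloxy)-2,6,6-trimethylcyclohex-1-en-1-yl]-3-methylpent-2-en-4-yn-1-ol | CC1=C(C#C/C(C)=C/CO)C(C)(C)C[C@H](O[Si](C)(C)C(C)(C)C)C1 | intermediate
7 | tert-butyl{[(1R)-4-[(3E)-5-bromo-3-methylpent-3-en-1-yn-1-yl]-3,5,5-trimethylcyclohex-3-en-1-yl]oxy}dimethylsilane | CC1=C(C#C/C(C)=C/CBr)C(C)(C)C[C@H](O[Si](C)(C)C(C)(C)C)C1 | intermediate
8 | tributyl{(2E)-5-[(4R)-4-(tert-butyldimethylsilyloxy)-2,6,6-trimethylcyclohex-1-en-1-yl]-3-methylpent-2-en-4-yn-1-yl}phosphonium bromide | CC1=C(C#C/C(C)=C/C[P+](CCCC)(CCCC)CCCC)C(C)(C)C[C@H](O[Si](C)(C)C(C)(C)C)C1.[Br-] | intermediate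
9 | (2E,4E,6E)-2,7-dimethylocta-2,4,6-trienedial | O=C/C(C)=C/C=C/C=C(C)/C=O | starting material
10 | tributylphosphonium ylide of 8 | CC1=C(C#C/C(C)=C/C=P(CCCC)(CCCC)CCCC)C(C)(C)C[C@H](O[Si](C)(C)C(C)(C)C)C1 | intermediate
11 | (2E,4E,6E,8E,10E)-13-[(4R)-4-(tert-butyldimethylsilyloxy)-2,6,6-trimethylcyclohex-1-en-1-yl]-2,7,11-trimethyltrideca-2,4,6,8,10-pentaen-12-ynal | CC1=C(C#C/C(C)=C/C=C/C(C)=C/C=C/C=C(C)/C=O)C(C)(C)C[C@H](O[Si](C)(C)C(C)(C)C)C1 | intermediate
12 | geraniol, (2E)-3,7-dimethylocta-2,6-dien-1-ol | CC(C)=CCC/C(C)=C/CO | starting material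
13 | tert-butyl{[(2E)-3,7-dimethylocta-2,6-dien-1-yl]oxy}dimethylsilane | CC(C)=CCC/C(C)=C/CO[Si](C)(C)C(C)(C)C | intermediate
14 | tert-butyl{[(2E)-6-chloro-3,7-dimethylocta-2,7-dien-1-yl]oxy}dimethylsilane (racemic) | C=C(C)C(Cl)CC/C(C)=C/CO[Si](C)(C)C(C)(C)C | intermediate
15 | [(6E)-8-(tert-butyldimethylsilyloxy)-2,6-dimethylocta-2,6-dien-1-yl]magnesium chloride (allylic Grignard reagent, drawn in its primary form) | Cl[Mg]CC(C)=CCC/C(C)=C/CO[Si](C)(C)C(C)(C)C | intermediate
16 | (5E)-7-(tert-butyldimethylsilyloxy)-5-methyl-2-(prop-1-en-2-yl)hept-5-enoic acid (racemic) | C=C(C)C(CC/C(C)=C/CO[Si](C)(C)C(C)(C)C)C(=O)O | intermediate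
17 | 2-methylpropene (isobutylene) | C=C(C)C | starting material
18 | (5E)-7-(tert-butyldimethylsilyloxy)-5-methyl-2-(prop-1-en-2-yl)hept-5-enoyl chloride | C=C(C)C(CC/C(C)=C/CO[Si](C)(C)C(C)(C)C)C(=O)Cl | intermediate
19 | (5E)-7-(tert-butyldimethylsilyloxy)-5-methyl-2-(prop-1-en-2-yl)hepta-1,5-dien-1-one (alkyl(isopropenyl)ketene) | C=C(C)C(CC/C(C)=C/CO[Si](C)(C)C(C)(C)C)=C=O | intermediate
20 | 2-[(3E)-5-(tert-butyldimethylsilyloxy)-3-methylpent-3-en-1-yl]-3,3-dimethyl-2-(prop-1-en-2-yl)cyclobutan-1-one (racemic) | C=C(C)C1(CC/C(C)=C/CO[Si](C)(C)C(C)(C)C)C(=O)CC1(C)C | intermediate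
21 | 2-[(3E)-5-(tert-butyldimethylsilyloxy)-3-methylpent-3-en-1-yl]-3,3-dimethyl-2-(prop-1-en-2-yl)cyclobutan-1-ol (racemic, both diastereomers) | C=C(C)C1(CC/C(C)=C/CO[Si](C)(C)C(C)(C)C)C(O)CC1(C)C | intermediate
22 | potassium alkoxide of 21 | C=C(C)C1(CC/C(C)=C/CO[Si](C)(C)C(C)(C)C)C([O-])CC1(C)C.[K+] | intermediate
23 | 4-[(3E)-5-(tert-butyldimethylsilyloxy)-3-methylpent-3-en-1-yl]-3,5,5-trimethylcyclohex-3-en-1-ol (racemic) | CC1=C(CC/C(C)=C/CO[Si](C)(C)C(C)(C)C)C(C)(C)CC(O)C1 | intermediate
24 | (1R)-4-[(3E)-5-(tert-butyldimethylsilyloxy)-3-methylpent-3-en-1-yl]-3,5,5-trimethylcyclohex-3-en-1-yl acetate | CC1=C(CC/C(C)=C/CO[Si](C)(C)C(C)(C)C)C(C)(C)C[C@H](OC(C)=O)C1 | intermediate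
25 | (1R)-4-[(3E)-5-hydroxy-3-methylpent-3-en-1-yl]-3,5,5-trimethylcyclohex-3-en-1-yl acetate | CC1=C(CC/C(C)=C/CO)C(C)(C)C[C@H](OC(C)=O)C1 | intermediate
26 | (1R)-4-[(3E)-5-bromo-3-methylpent-3-en-1-yl]-3,5,5-trimethylcyclohex-3-en-1-yl acetate | CC1=C(CC/C(C)=C/CBr)C(C)(C)C[C@H](OC(C)=O)C1 | intermediate
27 | {(2E)-5-[(4R)-4-acetoxy-2,6,6-trimethylcyclohex-1-en-1-yl]-3-methylpent-2-en-1-yl}tributylphosphonium bromide | CC1=C(CC/C(C)=C/C[P+](CCCC)(CCCC)CCCC)C(C)(C)C[C@H](OC(C)=O)C1.[Br-] | intermediate
28 | tributylphosphonium ylide of 27 | CC1=C(CC/C(C)=C/C=P(CCCC)(CCCC)CCCC)C(C)(C)C[C@H](OC(C)=O)C1 | intermediate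
29 | (3R,3′R)-3′-O-acetyl-3-O-(tert-butyldimethylsilyl)-7,8-didehydro-7′,8′-dihydro-β,β-carotene-3,3′-diol (all-E) | CC1=C(C#C/C(C)=C/C=C/C(C)=C/C=C/C=C(C)/C=C/C=C(\C)CCC2=C(C)C[C@@H](OC(C)=O)CC2(C)C)C(C)(C)C[C@H](O[Si](C)(C)C(C)(C)C)C1 | intermediate
30 | (3R,3′R)-3-O-(tert-butyldimethylsilyl)-7,8-didehydro-7′,8′-dihydro-β,β-carotene-3,3′-diol (all-E) | CC1=C(C#C/C(C)=C/C=C/C(C)=C/C=C/C=C(C)/C=C/C=C(\C)CCC2=C(C)C[C@@H](O)CC2(C)C)C(C)(C)C[C@H](O[Si](C)(C)C(C)(C)C)C1 | intermediate
31 | (3R,3′R)-7,8-didehydro-7′,8′-dihydro-β,β-carotene-3,3′-diol (all-E) | CC1=C(C#C/C(C)=C/C=C/C(C)=C/C=C/C=C(C)/C=C/C=C(\C)CCC2=C(C)C[C@@H](O)CC2(C)C)C(C)(C)C[C@H](O)C1 | target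

**Totals and risks**

Total step count: 18. Longest linear sequence: 12 steps (steps 7–18, from geraniol); the ring A branch (steps 1–6) joins at step 17.

Steps most likely to fail:

Step 10. The alkyl(alkenyl)ketene may dimerise or oligomerise faster than it adds to an unactivated alkene. The fallback sets out from 16 and replaces the ketene by a far more electrophilic keteniminium ion. The acid is converted through 18 with dimethylamine into the N,N-dimethylamide F1. Triflic anhydride and 2,4,6-collidine in the presence of isobutylene 17 (keteniminium–alkene [2+2]) should give the cyclobutaniminium triflate F2. Hydrolysis with aqueous NaHCO3 returns to the route at 20.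

Step 12. Proton transfer to the ring-opened allyl anion (from the α-CH2 of the aldehyde) may outrun reclosure, so the ring opens without expanding. The fallback sets out from 20 and expands the ring at the ketone level. Direct irradiation (about 300 nm, MeCN) should bring about the photochemical 1,3-acyl shift of the β,γ-unsaturated cyclobutanone to the cyclohex-3-en-1-one F3. F3 is reduced at once (NaBH4, CeCl3, MeOH, −78 °C) before the double bond can move into conjugation, and the route is rejoined at 23.

Step 13. The lipase may discriminate poorly between the two CH2-flanked sides of the carbinol, giving insufficient enantiomeric enrichment. The fallback sets out from 23 and uses covalent resolution. Esterification with (S)-2-methoxy-2-phenylacetic acid (DCC, DMAP) gives two diastereomeric esters, which are separated by chromatography or crystallisation to give the (1R)-ester F4. Methanolysis (K2CO3, MeOH) gives the (R)-alcohol F5, and acetylation (Ac2O, pyridine) returns to the route at 24.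

Further compounds
F1 | step 10 | (5E)-7-(tert-butyldimethylsilyloxy)-N,N,5-trimethyl-2-(prop-1-en-2-yl)hept-5-enamide (racemic) | C=C(C)C(CC/C(C)=C/CO[Si](C)(C)C(C)(C)C)C(=O)N(C)C
F2 | step 10 | N-{2-[(3E)-5-(tert-butyldimethylsilyloxy)-3-methylpent-3-en-1-yl]-3,3-dimethyl-2-(prop-1-en-2-yl)cyclobutylidene}-N-methylmethanaminium trifluoromethanesulfonate (racemic) | C=C(C)C1(CC/C(C)=C/CO[Si](C)(C)C(C)(C)C)C(=[N+](C)C)CC1(C)C.[O-]S(=O)(=O)C(F)(F)F
F3 | step 12 | 4-[(3E)-5-(tert-butyldimethylsilyloxy)-3-methylpent-3-en-1-yl]-3,5,5-trimethylcyclohex-3-en-1-one | CC1=C(CC/C(C)=C/CO[Si](C)(C)C(C)(C)C)C(C)(C)CC(=O)C1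
F4 | step 13 | (1R)-4-[(3E)-5-(tert-butyldimethylsilyloxy)-3-methylpent-3-en-1-yl]-3,5,5-trimethylcyclohex-3-en-1-yl (2S)-2-methoxy-2-phenylacetate | CC1=C(CC/C(C)=C/CO[Si](C)(C)C(C)(C)C)C(C)(C)C[C@H](OC(=O)[C@@H](OC)c2ccccc2)C1
F5 | step 13 | (1R)-4-[(3E)-5-(tert-butyldimethylsilyloxy)-3-methylpent-3-en-1-yl]-3,5,5-trimethylcyclohex-3-en-1-ol | CC1=C(CC/C(C)=C/CO[Si](C)(C)C(C)(C)C)C(C)(C)C[C@H](O)C1
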